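The numbers in the tables are calculated from invented constants; the scatter is artificial.

The vessel is a closed, stirred flask at constant volume and constant temperature, and the target in it flattens well short of the charge.

| setting | oak | birch | flask |
|---|---|---|---|
| starting material | 10 mM | 5 mM | 10 mM |
| partner | 1.2 equiv | 1.2 equiv | 1.20 equiv |
| second substrate | 5 equiv | 5 equiv | 5.00 equiv |
| temperature | 60 °C | 66 °C | 60 °C |
| remark | the very flask that is asked about, followed so far | run made earlier |  |
| time |  |  | 20 h |

- oak (time / h: target / %, starting material / %): 1.50: 8.7, 92.7; 2.50: 11.3, 87.5; 4.00: 15.8, 84.2; 8.00: 21.2, 77.0; 12.0: 24.1, 75.5; 20.0: 25.5, 75.1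
- birch (time / h: target / %, starting material / %): 1.00: 4.9, 94.7; 2.50: 8.8, 91.2; 5.00: 12.4, 87.8; 8.00: 14.2, 86.3; 10.0: 14.6, 86.1; 15.0: 14.1, 84.6

(scatter of a reading: 0.5 percentage points)

- blue: at 20 h take out 90% of the target then present, then wait 10 h
- red: at 20 h raise the temperature by 20 K, then wait 10 h
- violet: change nothing and wait 10 h more
- green: at 20 h add partner, 50.0% of the amount charged, then wait 10 h

- what is taken out of target is counted as made
- additions bring no volume worth counting

- target, in percent of the starting material first charged, at 20 h
- which option adds most target ("none" when 2 percentage points or less is all one gets) (blue / red / violet / green / none)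
- target present, with what was taken out counted in, in percent of the starting material first charged, after violet
- target present, with what was taken out counted in, in percent of the starting material first charged, after green

Oak and birch both flatten, and two people read that differently. The first says each flask has reached balance (thermodynamic control): making and falling back have come level, like an inflow and a drain at a steady tank level. Reckoned with what is left, not what is made, one number should then hold at one temperature, and oak and birch differ in temperature as well as in concentration. This is the holding quotient, c(target) over c(starting material) times c(partner), with free partner taken as the charge minus the target, and the last oak reading gives 0.0359 mM⁻¹. The last birch reading, at 66 °C and 5 mM, gives 0.0315 mM⁻¹, although its target reads 14.1% against 25.5% at the last oak reading.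

The second says the partner decays at 0.23 per hour, the forecast's figure, and the reaction stops with it. The last oak reading of target is about twice the last birch reading, at twice the concentration and a lower temperature, and that fits this view too. Taking out target then gains nothing, while fresh partner restarts the flask.

I side with the first. After blue, the flask holds 10.0% of its target, the quotient drops to 0.00359 mM⁻¹, and by my reckoning refilling to 0.0359 mM⁻¹ at full relaxation makes 15 percentage points.

The forecast gives 25.4% at 20 h, 25.7% after violet, 34% after green, and chooses green, allowing blue 12 points, where I reckon 15 points, if the first view holds and none if the second does: “Green gains about 9 points in either picture, so it is the robust choice.”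

The flask gives 25.8% at 20 h, 26.0% after violet and 34.5% after green, and the best option is blue. Blue adds 13 points, green 8.7 points, violet 0.19 points and red −6.7 points.

    second substrate + partner ⇌ second product (K = 0.850 M⁻¹, k = 7.60 M⁻¹ h⁻¹, Ea = 58.0 kJ mol⁻¹, ΔH = −32.0 kJ mol⁻¹)
    starting material + partner ⇌ target (K = 39.0 M⁻¹, k = 5.70 M⁻¹ h⁻¹, Ea = 75.0 kJ mol⁻¹, ΔH = −24.0 kJ mol⁻¹)
    (constants at 60 °C)

Blue's 13 points in this flask stands against my 15 points at full relaxation. Taking away the backward run from target lifts this flask's target at 20 h from 25.8% to 59.5% and turns the answer to best, a large effect but not the whole of what is missing. The second view's choice belongs to the case without return: the fit of the same steps with nothing going back answers green, but this flask still has 75.3% of its partner free at 20.0 h. For the neighbour flask with 2.00 equiv of partner, 0.0359 mM⁻¹ gives 36.9% of target, and at 20 h that flask holds 37.6%.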